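The readings stem from a simulated flask for substances that don't exist; noise was put on by code.

At the reading, 20 h after the start, the winter flask and the simulated zeta run were charged with the same substrate and have received the same whole charge of partner. They differ in how long that partner has been inside. Zeta was charged at once, so its partner has been in for 20 h. Winter takes partner evenly over 16.0 h, so a portion enters on average at 8.00 h and has stayed 12.0 h at the reading. This average stay of the partner charge is the mean partner age.

| setting | zeta | eta | epsilon | theta | noon | winter | summer | midnight |
|---|---|---|---|---|---|---|---|---|
| substrate | 0.40 M | 0.56 M | 0.88 M | 0.40 M | 0.40 M | 0.40 M | 0.40 M | 0.40 M |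
| partner | 0.48 M | 0.48 M | 0.48 M | 0.72 M | 0.480 M | 0.480 M (fed, over 16.0 h) | 0.480 M | 0.480 M |
| remark | run made earlier | run made earlier | run made earlier | run made earlier | a closed flask charged with all of it at once and left for 20 h | all but partner at the start; partner goes in evenly over 16.0 h, the run ends at 20 h | a single well-mixed tank run continuously and read at steady state, 200 h in it on average | a single well-mixed tank run continuously and read at steady state, 20 h in it on average |
| time |  |  |  |  | 20 h | 20 h |  |  |

| zeta: time / h | zeta: product / % | eta: time / h | eta: product / % | epsilon: time / h | epsilon: product / % | theta: time / h | theta: product / % |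
|---|---|---|---|---|---|---|---|
| 1.50 | 0.3 | 3.00 | 2.5 | 1.33 | 0 | 1.33 | 0.5 |
| 3.00 | 1.7 | 6.00 | 5.5 | 4.00 | 2.8 | 4.00 | 4.5 |
| 6.00 | 7.0 | 10.0 | 13.1 | 8.00 | 8.5 | 8.00 | 14.5 |
| 10.0 | 12.7 | 12.0 | 16.3 | 12.0 | 13.7 | 12.0 | 22.7 |
| 20.0 | 26.8 | 15.0 | 19.7 | 15.0 | 17.7 | 15.0 | 27.5 |

(standard deviation of a reading: 0.5 percentage points)

- the stated concentrations are those of everything mixed, before any reaction; amounts are the same in each set-up
- the feed brings no volume worth counting
- the earlier runs were made in a closed, stirred flask
- a reading or a percentage of product counts all its forms, free or not

* order of the set-ups by the amount of product at the outlet or at the end, in percent of the substrate put in, highest first (noon / winter / summer / midnight)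
* amount of product at the outlet or at the end, in percent of the substrate put in, noon
* amount of product at the outlet or at the end, in percent of the substrate put in, winter
* amount of product at the outlet or at the end, in percent of the substrate put in, summer
* amount of product at the outlet or at the end, in percent of the substrate put in, midnight

After a short induction period, zeta's product readings climb on a nearly straight line: 0.0143 /h of the substrate charge from 6.00 h to 10.0 h, and 0.0141 /h from 10.0 h to 20.0 h. This rise, reckoned as a fraction of the charge, goes with partner rather than with substrate. Theta, with 0.72 M partner against 0.48 M, gains 0.0186 /h, faster than zeta. Epsilon, with 0.88 M substrate against 0.40 M, gains 0.0131 /h, close to zeta. So, for zeta's charge, the rise can be frozen and charged per hour of partner age. Zeta ends at 26.8 % because its partner is older than winter's, and taking 8.00 h of age off that reading puts winter at 15.5 % by this reckoning.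

The forecast orders the set-ups summer > noon > midnight > winter and gives noon 26.6 %, summer 64 %, midnight 22 % and, saying of winter that “partner averages low early on”, winter 16.5 %; its winter lies above the reckoning here.

The set-ups stand in the order summer > noon > midnight > winter: noon 26.4 %, summer 56.7 %, midnight 20.5 % and winter 16.9 %, the last being 1.4 percentage points above the reckoning, with the forms of product counted in. Winter's partner concentration peaks at 17.3 % of the whole charge per starting volume.

    substrate ⇌ open intermediate (K = 0.700, k = 0.250 /h)
    partner → second intermediate (k = 0.360 /h)
    open intermediate + second intermediate ⇌ product (K = 65.0 /M, k = 0.120 /M/h)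
    substrate + product ⇌ idle adduct, settled at all times (K = 3.50 /M)

Product divided by mean partner age comes to 0.0141 /h of the substrate charge in winter, beside the frozen rise of 0.0141 /h. In noon, charged at once and so of age 20 h, it comes to 0.0132 /h.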